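The runs are calculated with made-up constants; scatter was added.

At early times a flask of substrate and coupling partner, on its way to target, shows how fast substrate leaves, and substrate is what is read.

| setting | west | south | north | east | south-east |
|---|---|---|---|---|---|
| substrate | 80.0 mM | 80.0 mM | 160 mM | 80.0 mM | 240 mM |
| coupling partner | 200 mM | 300 mM | 200 mM | 200 mM | 100 mM |
| target |  |  |  | 24.0 mM |  |
| time |  |  |  |  | 84 s |

- west run (time / s: [substrate] / mM): 3.4: 75.5; 6.4: 75.4; 12: 68.8; 23: 60.4; 44: 44.1; 84: 23.2
- south run (time / s: [substrate] / mM): 3.4: 76.9; 6.4: 74.9; 12: 70.2; 23: 60.5; 44: 41.5; 84: 18.7
- north run (time / s: [substrate] / mM): 3.4: 154.5; 6.4: 149.3; 12: 138.6; 23: 119.9; 44: 82.6; 84: 37.5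
- east run (time / s: [substrate] / mM): 3.4: 76.1; 6.4: 72.0; 12: 65.9; 23: 52.7; 44: 35.7; 84: 15.9

(each reading ± 0.8 mM)

- reaction order in [coupling partner] at the outset, round the charge of the west run, defined at two percent of the substrate turned into target
- reaction order in [substrate] at the outset, round the charge of the west run, defined at two percent of the substrate turned into target (one fixed amount of target, the same in the runs compared)
- substrate in the south-east run at 84 s, as a share of the substrate charged

- Overall: substrate + coupling partner -> target.
- Constant volume, constant temperature.
- The analysis sees a species whether free or bound.
- "The second partner" is coupling partner.
- An order is taken over about fifteen percent of the charge, up and down.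

In the west flask the natural logarithm of charge over reading at 23 s, divided by that time, gives 0.0122 /s. This is the leaving constant, the share of the substrate leaving per second at early times, an apparent first-order rate constant.

The settings can test it. If each leaving molecule needed partner, raising the partner by half from west to south would raise the constant by the same share. Yet at 23 s the south flask holds 75.6% of its charge and the west flask 75.5%, a gap within the scatter of 1.00% of the charge. Late the partner does show: at 84 s the south flask holds 23.4% and the west flask 29.0%. Twice the substrate should leave the share unchanged if leaving is first order, and the north flask holds 74.9% at 23 s. Inert target should change nothing, but the east flask holds 65.9% at 23 s, so added target speeds the loss.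

Up to 23 s a substrate molecule in the west, south or north flask stays substrate with a chance that reads as an exponential decay at about the leaving constant, but this does not last: at 84 s that constant gives 35.9% of the charge for the west flask, more than the 29.0% read there. In the south-east flask the partner, the limiting reagent, is charged at 41.7% of the substrate. Carrying the early constant to 84 s, with no partner in it and as a rough figure, the reckoning here commits to 35.8% of the charge left at 84 s, less than the 58.3% that would stay if each departure took one partner. For the orders, the readings up to 23 s describe substrate loss, near zero in partner and near one in substrate, while target made is not read, so no separate figure is offered.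

The forecast gives 0.04 in partner, 1 in substrate, and 58.7% (range 58% to 61%), since “the partner is limiting”. Its share stands 23 percentage points above the reckoning here.

    substrate ⇌ intermediate + by-product (0.01170 /s, 0.1170 /M/s)
    intermediate + coupling partner → target (0.7520 /M/s)
    2 coupling partner ⇌ idle reagent dimer, settled at all times (5.960 /M)
    substrate + coupling partner + target → 2 target (1.940 /M²/s)

The south-east flask holds 40.4% of its substrate at 84 s, and the orders come to 0.30 in partner and 0.63 in substrate. The substrate gone there is 59.6% of its charge, more than the partner's 41.7%. The leaving constant of that flask over 84 s is 0.0108 /s, against 0.0122 /s from the west flask. In the west flask that constant gives 23.5 s for a quarter of the charge to leave substrate, and the target made comes to a quarter of the charge at 35.2 s.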